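**Retrosynthetic overview**
1. The last bond cut is the quinone C5–O(aryl) bond to the ring C oxygen. The 18-membered ring is the only ring built in the route and is closed last, by a dehydrogenative oxa-Michael macrocyclisation of a seco-quinone.
2. The seco-quinone comes from a bis-stilbene nitrophenol. One flask saturates both C=C bonds, removes both benzyl groups and reduces NO2 to NH2. Fe(III)/H2O then turns the p-aminophenol into the methoxyquinone, so NO2 serves as the masked C4=O.
3. The ring A–O–ring B ether comes from an Ullmann coupling of a bromostilbene (rings A+D) with a stilbene phenol (rings B+C).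
4. Both stilbenes come from HWE olefinations of commercial aldehydes.

Assumption: the SMILES carries no stereodescriptor and the compound has no stereocentre. The macrocycle is taken as conformationally mobile, so no enantioselective step is needed.

Ring labels: A = para-phenylene, B = hydroxy/aryloxy ring, C = meta-phenylene, D = quinone.
Quinone numbering: C1=O lies between C2–OMe and C6–CH2CH2Ar, followed by C3–H, C4=O and C5–H.

**Step 1**
Reactants: 1 nitrosalicylaldehyde 2-hydroxy-3-methoxy-5-nitrobenzaldehyde; 2 diethyl (4-bromobenzyl)phosphonate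
Product: 3 bromostilbene 2-[(E)-2-(4-bromophenyl)ethenyl]-6-methoxy-4-nitrophenol
Conditions: KOtBu (2.3 equiv), THF–DMF, 0 → 40 °C; aq HCl work-up
Reagents that add atoms: none
Why: Horner–Wadsworth–Emmons olefination; the para-nitro group drains the phenoxide charge so the formyl group stays electrophilic, the E-stilbene forms, no stereocentre is created and the alkene geometry is erased in step 4.

**Step 2**
Reactants: 4 benzyl bromide 1-(benzyloxy)-3-(bromomethyl)benzene; 5 triethyl phosphite; 6 aldehyde 4-(benzyloxy)-3-hydroxybenzaldehyde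
Product: 8 stilbene phenol 2-(benzyloxy)-5-[(E)-2-[3-(benzyloxy)phenyl]ethenyl]phenol, via benzylphosphonate 7 (not isolated)
Conditions: 4 + 5 neat, 140 °C, volatiles off in vacuo; then 6, KOtBu (2.3 equiv), THF–DMF, 0 °C → rt; aq HCl work-up
Reagents that add atoms: none
Why: Michaelis–Arbuzov reaction followed by a Horner–Wadsworth–Emmons olefination; the phenoxide of 6 is meta to the formyl group and does not deactivate it, so the E-stilbene forms with the 3-OH left free for step 3.

**Step 3**
Reactants: 3 bromostilbene; 8 stilbene phenol (1.1 equiv)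
Product: 9 bis-stilbene 2-[(E)-2-(4-{2-(benzyloxy)-5-[(E)-2-[3-(benzyloxy)phenyl]ethenyl]phenoxy}phenyl)ethenyl]-6-methoxy-4-nitrophenol
Conditions: CuI (10 mol %), picolinic acid (20 mol %), K3PO4 (3.5 equiv), DMSO, 90 °C, Ar; acidic work-up
Reagents that add atoms: none
Why: Ullmann-type Cu(I)-catalysed diaryl ether synthesis; only the electron-rich phenoxide of 8 couples, because the 2,6-disubstituted 4-nitrophenoxide of 3 is too poor a nucleophile and therefore needs no protecting group.

**Step 4**
Reactants: 9 bis-stilbene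
Product: 12 seco-quinone 2-[2-(4-{2-hydroxy-5-[2-(3-hydroxyphenyl)ethyl]phenoxy}phenyl)ethyl]-6-methoxy-1,4-benzoquinone, via aminophenol 10 (not isolated), via quinone imine 11 (not isolated)
Conditions: H2 (3 bar), 10% Pd/C, THF–AcOH, rt; filtered under Ar into Fe2(SO4)3 (1.5 equiv), 1 M H2SO4/EtOAc, 0 °C, 15 min
Reagents that add atoms: water, O
Why: Catalytic hydrogenation/hydrogenolysis (two C=C, two OBn, NO2 to NH2) followed by the classical Fe(III) oxidation of a p-aminophenol to its quinone imine and acid hydrolysis; the aminophenol is oxidised far below the potential of the ring B and ring C phenols, and the chloride-free medium avoids HCl addition to the quinone.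

**Step 5**
Reactants: 12 seco-quinone
Product: 14 target CNP0332646.0 (marchantin-type bis(bibenzyl) methoxyquinone), via macrocyclic hydroquinone 13 (not isolated)
Conditions: syringe-pump addition of 12 (final 1 mM) to Cs2CO3 (30 mol %), 3,3',5,5'-tetra-tert-butyl-4,4'-diphenoquinone (1.1 equiv), 4 Å MS, DMF, Ar, 25 °C; AcOH quench
Reagents that add atoms: none
Why: Proposed new method: base-catalysed oxidative nucleophilic substitution of hydrogen (a dehydrogenative oxa-Michael reaction) of a phenol on a benzoquinone C–H, run as an 18-membered macrocyclisation; the 2-OMe group makes C4=O a vinylogous ester, so the C1=O/C6=C5 enone is the only strong acceptor and the caesium phenoxide of ring C (O-attack favoured by Cs+/DMF) adds reversibly at C5; the adduct aromatises to hydroquinone 13, which is estimated to be about 0.2 V easier to oxidise than the biphenol/diphenoquinone couple and is dehydrogenated irreversibly by the tert-butyl-shielded diphenoquinone, an acceptor that phenoxides cannot attack and that is too weak to oxidise the ring B or ring C phenols; no net acid forms, so the base is catalytic; attack at C2 only returns starting material because phenoxide leaves before methoxide; the ring B phenoxide could only close a strained 12-membered paracyclophane, and 1 mM pseudo-dilution suppresses oligomers; no stereocentre is formed; the closest known reaction types are the oxidative Michael amination and thiolation of quinones, the addition–elimination of phenoxides on haloquinones, and the use of this diphenoquinone as hydrogen acceptor in oxidative carbene catalysis.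

**Compound list**
1 | 2-hydroxy-3-methoxy-5-nitrobenzaldehyde | O=Cc1cc(cc(OC)c1O)[N+](=O)[O-] | starting material
2 | diethyl (4-bromobenzyl)phosphonate | CCOP(=O)(Cc1ccc(Br)cc1)OCC | starting material
3 | 2-[(E)-2-(4-bromophenyl)ethenyl]-6-methoxy-4-nitrophenol | COc1cc(cc(/C=C/c2ccc(Br)cc2)c1O)[N+](=O)[O-] | intermediate
4 | 1-(benzyloxy)-3-(bromomethyl)benzene | BrCc1cccc(OCc2ccccc2)c1 | starting material
5 | triethyl phosphite | CCOP(OCC)OCC | starting material
6 | 4-(benzyloxy)-3-hydroxybenzaldehyde | O=Cc1ccc(OCc2ccccc2)c(O)c1 | starting material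
7 | diethyl [3-(benzyloxy)benzyl]phosphonate (not isolated) | CCOP(=O)(Cc1cccc(OCc2ccccc2)c1)OCC | intermediate
8 | 2-(benzyloxy)-5-[(E)-2-[3-(benzyloxy)phenyl]ethenyl]phenol | Oc1cc(/C=C/c2cccc(OCc3ccccc3)c2)ccc1OCc1ccccc1 | intermediate
9 | 2-[(E)-2-(4-{2-(benzyloxy)-5-[(E)-2-[3-(benzyloxy)phenyl]ethenyl]phenoxy}phenyl)ethenyl]-6-methoxy-4-nitrophenol | COc1cc(cc(/C=C/c2ccc(Oc3cc(/C=C/c4cccc(OCc5ccccc5)c4)ccc3OCc3ccccc3)cc2)c1O)[N+](=O)[O-] | intermediate
10 | 4-amino-2-[2-(4-{2-hydroxy-5-[2-(3-hydroxyphenyl)ethyl]phenoxy}phenyl)ethyl]-6-methoxyphenol (not isolated) | COc1cc(N)cc(CCc2ccc(Oc3cc(CCc4cccc(O)c4)ccc3O)cc2)c1O | intermediate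
11 | 2-[2-(4-{2-hydroxy-5-[2-(3-hydroxyphenyl)ethyl]phenoxy}phenyl)ethyl]-4-imino-6-methoxycyclohexa-2,5-dien-1-one (not isolated) | COC1=CC(=N)C=C(CCc2ccc(Oc3cc(CCc4cccc(O)c4)ccc3O)cc2)C1=O | intermediate
12 | 2-[2-(4-{2-hydroxy-5-[2-(3-hydroxyphenyl)ethyl]phenoxy}phenyl)ethyl]-6-methoxy-1,4-benzoquinone | COC1=CC(=O)C=C(CCc2ccc(Oc3cc(CCc4cccc(O)c4)ccc3O)cc2)C1=O | intermediate
13 | macrocyclic hydroquinone, the 1,4-dihydro form of the target (not isolated) | COc1cc(O)c2c(CCc3ccc(cc3)Oc3cc(ccc3O)CCc3cccc(c3)O2)c1O | intermediate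
14 | CNP0332646.0, 18-membered bis(bibenzyl) 2-methoxy-5-aryloxy-6-alkyl-1,4-benzoquinone | COC1=CC(=O)C2=C(CCc3ccc(cc3)Oc3cc(ccc3O)CCc3cccc(c3)O2)C1=O | target

**Totals**
Total step count: 5.
Longest linear sequence: 4 steps (step 1 or step 2, then 3, 4, 5).

**Steps most likely to fail**

*Step 5 (the proposed new step).* The reversible O-addition may lose to C-arylation, to oligomerisation or to base-induced decay of the quinone. The fallback uses known chemistry, sets out from 12 and comes back at 14.
- Dry HCl in Et2O/CHCl3 adds 1,4 to the quinone. Chloride enters C5 for the same electronic reason and gives 2-chloro-3-[2-(4-{2-hydroxy-5-[2-(3-hydroxyphenyl)ethyl]phenoxy}phenyl)ethyl]-5-methoxybenzene-1,4-diol F1.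
- Fe2(SO4)3 in dilute H2SO4, as in step 4, oxidises it to 2-chloro-3-[2-(4-{2-hydroxy-5-[2-(3-hydroxyphenyl)ethyl]phenoxy}phenyl)ethyl]-5-methoxy-1,4-benzoquinone F2.
- Slow addition of F2 to Cs2CO3 in DMF (1 mM) closes the ring. This is the established addition–elimination of a phenoxide on a haloquinone.

*Step 3.* The anionic, electron-rich bromide 3 and the ortho-benzyloxy phenol 8 are both sluggish Ullmann partners. The fallback makes the ether on an activated fluoroarene before the A–D bridge exists. It sets out from 8 and comes back at 9.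
- SNAr of 8 with commercial 4-fluorobenzaldehyde (K2CO3, DMF, 130 °C) gives 4-{2-(benzyloxy)-5-[(E)-2-[3-(benzyloxy)phenyl]ethenyl]phenoxy}benzaldehyde F3.
- NaBH4 gives (4-{2-(benzyloxy)-5-[(E)-2-[3-(benzyloxy)phenyl]ethenyl]phenoxy}phenyl)methanol F4.
- ZnI2/P(OEt)3 converts this into diethyl (4-{2-(benzyloxy)-5-[(E)-2-[3-(benzyloxy)phenyl]ethenyl]phenoxy}benzyl)phosphonate F5.
- HWE reaction of F5 with 1 under the conditions of step 1 gives 9.

*Step 4.* Quinone imine 11 may be intercepted by unoxidised 10 or by the phenols before it hydrolyses. The fallback drops the nitrogen and brings in the C4 oxygen by aerobic oxygenation of a phenol. It sets out from 2 and comes back at 12.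
- HWE of 2 with commercial 2-(benzyloxy)-3-methoxybenzaldehyde gives 2-(benzyloxy)-1-[(E)-2-(4-bromophenyl)ethenyl]-3-methoxybenzene F6.
- Ullmann coupling with 8, as in step 3, gives 2-(benzyloxy)-1-[(E)-2-(4-{2-(benzyloxy)-5-[(E)-2-[3-(benzyloxy)phenyl]ethenyl]phenoxy}phenyl)ethenyl]-3-methoxybenzene F7.
- H2/Pd-C gives 2-[2-(4-{2-hydroxy-5-[2-(3-hydroxyphenyl)ethyl]phenoxy}phenyl)ethyl]-6-methoxyphenol F8.
- Co(salen)/O2 in DMF (salcomine oxidation) converts F8 into 12. Ring D is the most reactive phenol toward this oxidation, since it has two ortho donors and a free para position. Ring B is para-blocked but of similar electron-richness, so over-oxidation there is the weak point of this fallback.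

**Further compounds**
F1 | step 5 | 2-chloro-3-[2-(4-{2-hydroxy-5-[2-(3-hydroxyphenyl)ethyl]phenoxy}phenyl)ethyl]-5-methoxybenzene-1,4-diol | COc1cc(O)c(Cl)c(CCc2ccc(Oc3cc(CCc4cccc(O)c4)ccc3O)cc2)c1O
F2 | step 5 | 2-chloro-3-[2-(4-{2-hydroxy-5-[2-(3-hydroxyphenyl)ethyl]phenoxy}phenyl)ethyl]-5-methoxy-1,4-benzoquinone | COC1=CC(=O)C(Cl)=C(CCc2ccc(Oc3cc(CCc4cccc(O)c4)ccc3O)cc2)C1=O
F3 | step 3 | 4-{2-(benzyloxy)-5-[(E)-2-[3-(benzyloxy)phenyl]ethenyl]phenoxy}benzaldehyde | O=Cc1ccc(Oc2cc(/C=C/c3cccc(OCc4ccccc4)c3)ccc2OCc2ccccc2)cc1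
F4 | step 3 | (4-{2-(benzyloxy)-5-[(E)-2-[3-(benzyloxy)phenyl]ethenyl]phenoxy}phenyl)methanol | OCc1ccc(Oc2cc(/C=C/c3cccc(OCc4ccccc4)c3)ccc2OCc2ccccc2)cc1
F5 | step 3 | diethyl (4-{2-(benzyloxy)-5-[(E)-2-[3-(benzyloxy)phenyl]ethenyl]phenoxy}benzyl)phosphonate | CCOP(=O)(Cc1ccc(Oc2cc(/C=C/c3cccc(OCc4ccccc4)c3)ccc2OCc2ccccc2)cc1)OCC
F6 | step 4 | 2-(benzyloxy)-1-[(E)-2-(4-bromophenyl)ethenyl]-3-methoxybenzene | COc1cccc(/C=C/c2ccc(Br)cc2)c1OCc1ccccc1
F7 | step 4 | 2-(benzyloxy)-1-[(E)-2-(4-{2-(benzyloxy)-5-[(E)-2-[3-(benzyloxy)phenyl]ethenyl]phenoxy}phenyl)ethenyl]-3-methoxybenzene | COc1cccc(/C=C/c2ccc(Oc3cc(/C=C/c4cccc(OCc5ccccc5)c4)ccc3OCc3ccccc3)cc2)c1OCc1ccccc1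
F8 | step 4 | 2-[2-(4-{2-hydroxy-5-[2-(3-hydroxyphenyl)ethyl]phenoxy}phenyl)ethyl]-6-methoxyphenol | COc1cccc(CCc2ccc(Oc3cc(CCc4cccc(O)c4)ccc3O)cc2)c1O
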